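**Strategy.** The target, robinetinidol-(4α→2')-dihydrorobinetin, is cut at the bond between C4 of the upper flavan C-ring and C2' of the lower pyrogallol B-ring. Both halves then come from one commercial natural product, (+)-dihydrorobinetin. Borohydride reduction gives the flavan-3,4-diol; in dilute acid its C4 hydroxyl leaves as a benzylic cation stabilised by the para 7-OH and ortho O1 of ring A. In the key step a second dihydrorobinetin captures this cation through C2' (ortho to 3'-OH, para to 5'-OH; C2' and C6' are equivalent), while its own A-ring is switched off by the C4 carbonyl. One protecting-group-free operation forms the C4–C2' bond and sets C4 anti to the 3-OH.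

Key step: step 2

Assumption: (+)-(2R,3R)-dihydrorobinetin, the main heartwood flavonoid of Robinia pseudoacacia, is bought as the single natural enantiomer and supplies C2 and C3 of both halves.

Stereochemical reading of the target: the lower unit is (2R,3R), 2,3-trans. The upper unit is (2R,3S,4S), with 2-aryl α, 3-OH β and 4-aryl α, i.e. 2,3-trans-3,4-trans.

**Step 1**
Reactants: 1 (+)-dihydrorobinetin, (2R,3R)-3,7-dihydroxy-2-(3,4,5-trihydroxyphenyl)chroman-4-one
Product: 2 (+)-leucorobinetinidin, (2R,3S,4R)-2-(3,4,5-trihydroxyphenyl)chroman-3,4,7-triol (2,3-trans-3,4-trans flavan-3,4-diol)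
Conditions: NaBH4 (excess), EtOH, N2, 0 °C to rt; then H2O, AcOH to pH 6 at 0 °C, EtOAc extraction; used without delay
Reagents that add atoms: none
Why: Hydride 1,2-reduction of the aryl ketone, in which axial delivery to C4 of the half-chair with equatorial 2-aryl and 3-OH should give mainly the equatorial 4α-OH (4R), while C2 and C3 are untouched (C3 changes from R to S only through CIP priorities) and the C4 configuration is erased in step 2, so either epimer serves.

**Step 2**
Reactants: 2 (+)-leucorobinetinidin; 1 (+)-dihydrorobinetin (4 equiv, excess recovered)
Product: 4 robinetinidol-(4α→2')-dihydrorobinetin, via flavan-4-yl cation 3 (not isolated)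
Conditions: 1 (4 equiv), 0.1 M aq. HCl, N2, 25 °C, slow addition of 2, 24 h; EtOAc extraction, Sephadex LH-20 (EtOH), then reversed-phase HPLC
Reagents that add atoms: none
Why: Brønsted-acid SN1 Friedel–Crafts alkylation of the kind used in biomimetic proanthocyanidin synthesis: protonation of the benzylic 4-OH of 2 and loss of water give cation 3, an O-protonated A-ring p-quinone methide stabilised by 7-OH (para to C4a) and O1 (ortho). The pyrogallol B-ring of 1 attacks through C2' (identical with C6' by the local symmetry of that ring), which is ortho to 3'-OH and para to 5'-OH, and loss of a proton restores the arene; no ring is closed. The new C4 stereocentre is under substrate control: in the sofa-shaped cation the 2-aryl and 3-OH groups are quasi-equatorial and the arene should add to the α-face, anti to the 3β-OH, so the 3,4-trans (4S) adduct is expected as the major diastereomer and the 3,4-cis epimer as the minor one, to be removed by chromatography. Site selectivity within 1 is secured because O1 and 7-OH of its A-ring are conjugated to the C4 ketone, which leaves the B-ring as the only nucleophilic arene, and 1 cannot ionise itself. Cross-coupling over self-condensation of 2 (through its resorcinol-type A-ring or its own B-ring) and over further alkylation of the product is secured by the excess of 1 and the slow addition of 2, and the C4–aryl bond of a 5-deoxy flavan should be stable to 0.1 M HCl once formed.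

**Compound list**
1 | (+)-dihydrorobinetin, (2R,3R)-3,7-dihydroxy-2-(3,4,5-trihydroxyphenyl)chroman-4-one | O=C1c2ccc(O)cc2O[C@H](c2cc(O)c(O)c(O)c2)[C@H]1O | starting material
2 | (+)-leucorobinetinidin, (2R,3S,4R)-2-(3,4,5-trihydroxyphenyl)chroman-3,4,7-triol | O[C@@H]1c2ccc(O)cc2O[C@H](c2cc(O)c(O)c(O)c2)[C@H]1O | intermediate
3 | (2R,3S)-3,7-dihydroxy-2-(3,4,5-trihydroxyphenyl)chroman-4-ylium cation (O-protonated A-ring p-quinone methide) | [CH+]1c2ccc(O)cc2O[C@H](c2cc(O)c(O)c(O)c2)[C@H]1O | intermediate (not isolated)
4 | robinetinidol-(4α→2')-dihydrorobinetin, (2R,3R)-3,7-dihydroxy-2-{3,4,5-trihydroxy-2-[(2R,3S,4S)-3,7-dihydroxy-2-(3,4,5-trihydroxyphenyl)chroman-4-yl]phenyl}chroman-4-one | O=C1c2ccc(O)cc2O[C@H](c2cc(O)c(O)c(O)c2[C@@H]2c3ccc(O)cc3O[C@H](c3cc(O)c(O)c(O)c3)[C@H]2O)[C@H]1O | target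

**Total step count:** 2
**Longest linear sequence:** 2 steps (1 → 2 → 4; compound 1 enters a second time as the coupling partner)

**Steps most likely to fail** (the route has only two steps, so both are ranked)

1. Step 2. The cation may be consumed by self-condensation of 2 and by further alkylation of the product (oligomerisation). Ionisation of the 5-deoxy diol in dilute acid may be slow, attack at the hindered C2' position may be sluggish, and facial discrimination at C4 may be modest. Fallback: the route sets out from compound 2, which is heated with excess benzyl mercaptan and acetic acid in EtOH. The strongly nucleophilic thiol should trap the cation ahead of any arene and give the isolable thioether (2R,3R,4R)-4-(benzylsulfanyl)-2-(3,4,5-trihydroxyphenyl)chroman-3,7-diol F1 (the 3,4-trans isomer is drawn; either C4 epimer serves, since C4 is ionised again). F1 is then treated with AgBF4 in THF at 0 °C in the presence of excess 1. Thiophilic abstraction of the sulfanyl group should generate cation 3 irreversibly in an aprotic medium at low temperature, where the only nucleophile present in quantity is the B-ring of 1. The fallback returns to the route at compound 4.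

2. Step 1. In the basic borohydride medium the free phenoxides may trigger C-ring opening and C2 epimerisation through the B-ring quinone methide, and the pyrogallol may oxidise in air. The acid-labile diol may also self-condense during work-up and concentration. Fallback: the route sets out from compound 1, which is silylated on its four phenols (TBSCl 4.4 equiv, imidazole, DMF, 0 °C) to 7,3',4',5'-tetra-O-(tert-butyldimethylsilyl)dihydrorobinetin F2. With no phenoxide available, reduction of the ketone (NaBH4, THF–EtOH, 0 °C) should give 7,3',4',5'-tetra-O-(tert-butyldimethylsilyl)leucorobinetinidin F3, which can be purified on silica and stored. Buffered desilylation (TBAF, AcOH, THF, 0 °C) immediately before the coupling returns to the route at compound 2.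

**Further compounds**
F1 | step 2 | (2R,3R,4R)-4-(benzylsulfanyl)-2-(3,4,5-trihydroxyphenyl)chroman-3,7-diol | c1ccccc1CS[C@@H]1c2ccc(O)cc2O[C@H](c2cc(O)c(O)c(O)c2)[C@H]1O
F2 | step 1 | (2R,3R)-7-(tert-butyldimethylsilyloxy)-3-hydroxy-2-[3,4,5-tris(tert-butyldimethylsilyloxy)phenyl]chroman-4-one | O=C1c2ccc(O[Si](C)(C)C(C)(C)C)cc2O[C@H](c2cc(O[Si](C)(C)C(C)(C)C)c(O[Si](C)(C)C(C)(C)C)c(O[Si](C)(C)C(C)(C)C)c2)[C@H]1O
F3 | step 1 | (2R,3S,4R)-7-(tert-butyldimethylsilyloxy)-2-[3,4,5-tris(tert-butyldimethylsilyloxy)phenyl]chroman-3,4-diol | O[C@@H]1c2ccc(O[Si](C)(C)C(C)(C)C)cc2O[C@H](c2cc(O[Si](C)(C)C(C)(C)C)c(O[Si](C)(C)C(C)(C)C)c(O[Si](C)(C)C(C)(C)C)c2)[C@H]1O
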